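(Readings and results are calculated from invented constants.)

| setting | Friday's | Tuesday's | flask |
|---|---|---|---|
| left-handed substrate | 0.50 M | 0.50 M | 0.50 M |
| right-handed substrate | 0.50 M | 0.50 M | 0.50 M |
| partner | 2 equiv | 2 equiv | 2.00 equiv |
| free catalyst | 10 mol% | 10 mol% | 10 mol% |
| impurity | 92 mM | 150 mM | 66 mM |
| remark | run made earlier | run made earlier |  |
| time |  |  | 10 d |

- Friday's (time / d: left-handed substrate / %, right-handed substrate / %): 2.50: 41.2, 49.6; 5.00: 39.1, 50.0; 8.00: 38.0, 49.4; 10.0: 38.1, 49.4; 12.0: 38.0, 49.8
- Tuesday's (time / d: left-handed substrate / %, right-handed substrate / %): 1.04: 45.3, 49.8; 1.67: 44.5, 49.6; 3.00: 42.8, 49.8; 6.00: 42.9, 49.8; 12.0: 42.3, 50.0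

(scatter of a reading: 0.5 percentage points)

- free catalyst is single-handed; left-handed substrate and right-handed substrate are mirror images of each other, charged as a racemate, each of them at the stated concentration
- the numbers in the tables scatter with a standard deviation of 0.5 percentage points
- an excess is the difference of the two amounts in percent of their sum
- an excess is below zero if the other one leads

1. part of the left-handed substrate and right-handed substrate charged together that has reacted at 10 d
2. excess of left-handed product over right-handed product in the product at 10 d
3. excess of right-handed substrate over left-handed substrate among what is left of the two at 10 d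

Tuesday's run, with 150 mM of impurity, shows the stages quickly: left-handed substrate reads 45.3% by 1.04 d, while right-handed substrate reads 49.8% and stays there within the scatter, so the single-handed free catalyst works almost on one hand. In the middle that run is already flat, at 42.8% by 3.00 d, whereas Friday's run, with 92 mM, goes on falling to 38.0% at 8.00 d. At the end both stand still with left-handed substrate plainly present, so I read a catalyst that dies, not a substrate that runs out.

If free catalyst dies pseudo-first-order in impurity, the total it turns over goes as one over c(impurity), so I multiply c(impurity) by the natural logarithm of the left-handed charge over its stopping level. Friday's run gives 25.2 mM, Tuesday's gives 25.1 mM, and I carry their mean, 25.2 mM, as the poison budget. For the flask, with 66 mM of impurity, it puts the stop near 34.1% of left-handed substrate. One thing to watch is that the 50.0 mM of catalyst charged is a larger share of the impurity in this flask than in Tuesday's run, so if the two are used one for one, c(impurity) sags and left-handed substrate may end below my figure.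

The forecast gives 15.8% reacted (14.5% to 18%), 96.8% in the product (92% to 100%) and 18.1% in what is left (16.3% to 21%), with left-handed substrate at 34.5%, slightly above mine, and says of the stop: “It reflects catalyst death caused by the impurity.”

The flask gives 17.2% reacted, 95.6% in the product and 19.8% in what is left, inside the three ranges.

    free catalyst → spent catalyst A (k = 0.0140 h⁻¹)
    free catalyst + right-handed substrate ⇌ catalyst intermediate B (K = 0.770 M⁻¹, k = 92.0 M⁻¹ h⁻¹)
    partner + catalyst intermediate A → free catalyst + left-handed product (k = 0.120 M⁻¹ h⁻¹)
    partner + catalyst intermediate B → free catalyst + right-handed product (k = 0.0430 M⁻¹ h⁻¹)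
    free catalyst + impurity → spent catalyst B (k = 4.30 M⁻¹ h⁻¹)
    free catalyst + left-handed substrate ⇌ catalyst intermediate A (K = 16.0 M⁻¹, k = 31.0 M⁻¹ h⁻¹)
    2 free catalyst ⇌ resting dimer, settled at all times (K = 3400 M⁻¹)

Left-handed substrate ends past my figure, at 32.0% by 100 d, a budget of 29.5 mM against 25.2 mM, and impurity stands at 34.3% of its charge at 10.0 d. The excess in the product rests on the back reaction of catalyst intermediate B to free catalyst and right-handed substrate: the same flask without that back reaction gives −93.0% in place of 95.6%. In the neighbour flask with 0.17 M of impurity, the budget foretells 43.1% of left-handed substrate, and that flask holds 43.7% at 10.0 d.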